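**Strategy.** Ring A is not taken from a phloroglucinol but grown onto an enantiopure ring C. The four carbons C5 to C8 are annulated onto the C4a=C8a enol ether bond of a (2S)-2-aryl-2,3-dihydropyran-4-one, which fixes the C8 prenyl group between C8a (bearing O1) and the oxygenated C7 and leaves C6 as CH. In one operation, photochemical Wolff rearrangement of an α-prenyl diazo ketone and vinylketene–siloxyalkyne benzannulation form C8–C8a, C7–C8, C5–C6 and C4a–C5 and give the 5-hydroxy-7-silyloxyflavanone. The precursor is the ring C pyranone bearing the 2-diazo-5-methylhex-4-enoyl group at the future C8a and ring B as its bis(triisopropylsilyl) ether, so a single fluoride treatment ends the synthesis.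

Key step: step 8

Remark: (triisopropylsilyloxy)acetylene 15 is a known, distillable silyl ynol ether; it is assumed to be in stock (bought, or made beforehand by O-silylation of lithium ethynolate with triisopropylsilyl chloride) and is counted as a starting material.

Notation: Ar = 3,4-bis(triisopropylsilyloxy)-5-(3-methylbut-2-en-1-yl)phenyl. Pyranones carry pyranone locants; from compound 19 on, flavanone locants are used.

**Step 1**
Reactants: 1 3-bromo-4,5-dihydroxybenzaldehyde
Product: 2 3-bromo-4,5-bis(triisopropylsilyloxy)benzaldehyde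
Conditions: TIPSOTf (2.4 equiv), 2,6-lutidine (3 equiv), CH2Cl2, 0 °C → rt
Reagents that add atoms: triisopropylsilyl trifluoromethanesulfonate, CC(C)[Si](OS(=O)(=O)C(F)(F)F)(C(C)C)C(C)C
Why: Phenol O-silylation with the silyl triflate and 2,6-lutidine is fast even at the flanked O4, and aryl triisopropylsilyl ethers tolerate Lewis acids, organozinc reagents, lithium amide at low temperature and tin hydroxide, yet leave with fluoride at the end together with the ring A silyl ether.

**Step 2**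
Reactants: 2 3-bromo-4,5-bis(triisopropylsilyloxy)benzaldehyde
Product: 3 3-(3-methylbut-2-enyl)-4,5-bis(triisopropylsilyloxy)benzaldehyde (Ar-CHO)
Conditions: tributyl(prenyl)stannane (1.3 equiv), Pd(PPh3)4 (5 mol %), DMF, 100 °C
Reagents that add atoms: tributyl(3-methylbut-2-en-1-yl)stannane, CCCC[Sn](CCCC)(CCCC)CC=C(C)C
Why: Stille coupling, in which oxidative addition of the aryl bromide to zerovalent palladium, transfer of the allyl group from tin and reductive elimination at the less hindered primary terminus should give the linear prenyl arene, while aldehyde and silyl ethers are inert under these neutral conditions.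

**Step 3**
Reactants: 4 methyl 2,4-dioxopentanoate
Product: 5 methyl (2Z)-2,4-bis(trimethylsilyloxy)penta-2,4-dienoate
Conditions: TMSOTf (2.2 equiv), Et3N (2.6 equiv), Et2O, 0 °C → rt
Reagents that add atoms: trimethylsilyl trifluoromethanesulfonate, C[Si](C)(C)OS(=O)(=O)C(F)(F)F
Why: Soft enolisation with TMSOTf/Et3N silylates the chelated enol at O2 and then the methyl ketone through its dienolate, the standard route from 1,3-dicarbonyl compounds to 1,3-bis(silyloxy)dienes, and leaves a nucleophilic CH2 terminus.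

**Step 4**
Reactants: 3 Ar-CHO; 5 methyl (2Z)-2,4-bis(trimethylsilyloxy)penta-2,4-dienoate
Product: 7 methyl (2S)-2-Ar-4-oxo-3,4-dihydro-2H-pyran-6-carboxylate, via aldol adduct 6 (not isolated)
Conditions: Ti(OiPr)4 (10 mol %), (S)-BINOL (10 mol %), 4 Å MS, THF, −20 °C → rt; then TFA, CH2Cl2, 0 °C
Reagents that add atoms: none
Why: Titanium–BINOL-catalysed vinylogous Mukaiyama aldol addition of the CH2 terminus of 5 to the aldehyde (a stepwise hetero-Diels–Alder reaction), in which the (S)-BINOL complex is expected to leave the Si face open as in allylations and aldol additions of aryl aldehydes and so to set (S) at the carbinol carbon (the ligand antipode would be taken if analysis showed the opposite sense), followed by acid-induced addition of that oxygen to C2 of the enoate with loss of the silyl groups, which closes ring C without touching the new center.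

**Step 5**
Reactants: 7 methyl (2S)-2-Ar-4-oxo-3,4-dihydro-2H-pyran-6-carboxylate
Product: 8 (2S)-2-Ar-4-oxo-3,4-dihydro-2H-pyran-6-carboxylic acid
Conditions: Me3SnOH (4 equiv), ClCH2CH2Cl, 70 °C; then 0.1 M aq. HCl wash
Reagents that add atoms: trimethyltin hydroxide, C[Sn](C)(C)O
Why: Me3SnOH converts the methyl ester to the tin carboxylate under nearly neutral conditions, so that C3 is not enolised and ring C cannot open by β-elimination of O1 (which would erase C2), and the hindered aryl silyl ethers are not attacked.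

**Step 6**
Reactants: 8 (2S)-2-Ar-4-oxo-3,4-dihydro-2H-pyran-6-carboxylic acid; 9 5-bromo-2-methylpent-2-ene
Product: 12 (2S)-2-Ar-6-(5-methylhex-4-enoyl)-2,3-dihydro-4H-pyran-4-one, via acid chloride 10 (not isolated), via alkylzinc bromide 11 (not isolated)
Conditions: 9, Zn dust, LiCl, THF, 50 °C (gives 11); 8, 1-chloro-N,N,2-trimethylprop-1-en-1-amine (1.05 equiv), CH2Cl2, 0 °C → rt (gives 10); then 10 + 11 (1.3 equiv), Pd(PPh3)4 (5 mol %), THF, 0 °C → rt
Reagents that add atoms: none
Why: Negishi acylation, in which the chloroenamine makes the acid chloride without HCl (which would add to the prenyl alkene), zerovalent palladium inserts into the C–Cl bond, and the alkylzinc bromide, too weakly basic and nucleophilic to touch the ring C ketone, the enone or C3–H, transfers the 4-methylpent-3-enyl group.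

**Step 7**
Reactants: 12 (2S)-2-Ar-6-(5-methylhex-4-enoyl)-2,3-dihydro-4H-pyran-4-one
Product: 14 (2S)-2-Ar-6-(2-diazo-5-methylhex-4-enoyl)-2,3-dihydro-4H-pyran-4-one, via trifluoroacetyl diketone 13 (not isolated)
Conditions: LiN(SiMe3)2 (1.1 equiv), THF, −78 °C; CF3CO2CH2CF3 (1.2 equiv); aq. HCl quench; then MsN3 (1.5 equiv), Et3N (1.5 equiv), H2O (1 equiv), MeCN, rt
Reagents that add atoms: methanesulfonyl azide, CS(=O)(=O)N=[N+]=[N-]
Why: Danheiser detrifluoroacetylative diazo transfer, in which kinetic deprotonation at −78 °C takes the side-chain CH2 of the true ketone and not the less acidic, more hindered C3–H of the vinylogous ester, the enolate is C-trifluoroacetylated, and mesyl azide with Et3N then transfers N2 to the activated carbon with cleavage of the trifluoroacetyl group under mild conditions.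

**Step 8**
Reactants: 14 (2S)-2-Ar-6-(2-diazo-5-methylhex-4-enoyl)-2,3-dihydro-4H-pyran-4-one; 15 (triisopropylsilyloxy)acetylene
Product: 20 (2S)-2-Ar-5-hydroxy-8-(3-methylbut-2-enyl)-7-(triisopropylsilyloxy)-2,3-dihydro-4H-chromen-4-one, via vinylketene 16 (not isolated), via cyclobutenone 17 (not isolated), via dienylketene 18 (not isolated), via cyclohexadienone 19 (not isolated)
Conditions: 15 (3 equiv), hν (450 nm LEDs), degassed ClCH2CH2Cl, 20 °C; then 80 °C
Reagents that add atoms: none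
Why: Light absorbed by the diazo ketone expels N2 with 1,2-shift of the ring C alkenyl carbon (the future C8a) to the diazo carbon, giving vinylketene 16; the siloxyalkyne adds [2+2] across the ketene C=C to give 4-alkenylcyclobutenone 17, which opens (4π, by light or on warming) to dienylketene 18. Ring A closes by thermal 6π-electrocyclisation of 18 (C4a–C5), and cyclohexadienone 19 enolises to the hydrogen-bonded 5-phenol 20. The closest known reaction is the Danheiser benzannulation in its photochemical Wolff form, established for alkenyl and aryl diazo ketones with siloxyalkynes. No stereocenter is created, and C2 stays (S) because the sequence is neutral and never enolises C3. Regiochemistry requires the nucleophilic CH carbon of 15 to bond to the electrophilic ketene carbon (C5), which the oxygen donor of the alkyne secures and which puts H at C6 and the silyloxy group at C7, while the prenyl group already sits on the diazo carbon and can only become C8. The Wolff shift must outrun 1,2-hydride shift from the prenyl CH2, and for that reason direct photolysis (no metal carbenoid), long-wavelength light that leaves the enone and aryl chromophores unexcited and an excess of 15 are chosen.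

**Step 9**
Reactants: 20 (2S)-2-Ar-5-hydroxy-8-(3-methylbut-2-enyl)-7-(triisopropylsilyloxy)-2,3-dihydro-4H-chromen-4-one
Product: 21 (2S)-2-[3,4-dihydroxy-5-(3-methylbut-2-enyl)phenyl]-5,7-dihydroxy-8-(3-methylbut-2-enyl)-2,3-dihydro-4H-chromen-4-one
Conditions: TBAF (3.3 equiv), AcOH (3.5 equiv), THF, 0 °C → rt
Reagents that add atoms: none
Why: Fluoride cleaves all three aryl O–Si bonds, while acetic acid keeps the liberated phenols protonated so that the flavanone neither opens to the chalcone (which would racemise C2) nor meets the strong acid that would cyclise the o-prenylphenols to chromans.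

**Compound list**

1 | 3-bromo-4,5-dihydroxybenzaldehyde | O=Cc1cc(O)c(O)c(Br)c1 | starting material
2 | 3-bromo-4,5-bis(triisopropylsilyloxy)benzaldehyde | O=Cc1cc(Br)c(O[Si](C(C)C)(C(C)C)C(C)C)c(O[Si](C(C)C)(C(C)C)C(C)C)c1 | intermediate
3 | 3-(3-methylbut-2-enyl)-4,5-bis(triisopropylsilyloxy)benzaldehyde | O=Cc1cc(CC=C(C)C)c(O[Si](C(C)C)(C(C)C)C(C)C)c(O[Si](C(C)C)(C(C)C)C(C)C)c1 | intermediate
4 | methyl 2,4-dioxopentanoate | COC(=O)C(=O)CC(C)=O | starting material
5 | methyl (2Z)-2,4-bis(trimethylsilyloxy)penta-2,4-dienoate | COC(=O)/C(O[Si](C)(C)C)=C/C(=C)O[Si](C)(C)C | intermediate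
6 | methyl (2Z,6S)-6-[3,4-bis(triisopropylsilyloxy)-5-(3-methylbut-2-enyl)phenyl]-4-oxo-2,6-bis(trimethylsilyloxy)hex-2-enoate | COC(=O)/C(O[Si](C)(C)C)=C/C(=O)C[C@H](O[Si](C)(C)C)c1cc(CC=C(C)C)c(O[Si](C(C)C)(C(C)C)C(C)C)c(O[Si](C(C)C)(C(C)C)C(C)C)c1 | intermediate
7 | methyl (2S)-2-[3,4-bis(triisopropylsilyloxy)-5-(3-methylbut-2-enyl)phenyl]-4-oxo-3,4-dihydro-2H-pyran-6-carboxylate | CC(C)=CCc1cc([C@@H]2CC(=O)C=C(C(=O)OC)O2)cc(O[Si](C(C)C)(C(C)C)C(C)C)c1O[Si](C(C)C)(C(C)C)C(C)C | intermediate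
8 | (2S)-2-[3,4-bis(triisopropylsilyloxy)-5-(3-methylbut-2-enyl)phenyl]-4-oxo-3,4-dihydro-2H-pyran-6-carboxylic acid | CC(C)=CCc1cc([C@@H]2CC(=O)C=C(C(=O)O)O2)cc(O[Si](C(C)C)(C(C)C)C(C)C)c1O[Si](C(C)C)(C(C)C)C(C)C | intermediate
9 | 5-bromo-2-methylpent-2-ene | CC(C)=CCCBr | starting material
10 | (2S)-2-[3,4-bis(triisopropylsilyloxy)-5-(3-methylbut-2-enyl)phenyl]-4-oxo-3,4-dihydro-2H-pyran-6-carbonyl chloride | CC(C)=CCc1cc([C@@H]2CC(=O)C=C(C(=O)Cl)O2)cc(O[Si](C(C)C)(C(C)C)C(C)C)c1O[Si](C(C)C)(C(C)C)C(C)C | intermediate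
11 | (4-methylpent-3-en-1-yl)zinc bromide | CC(C)=CCC[Zn]Br | intermediate
12 | (2S)-2-[3,4-bis(triisopropylsilyloxy)-5-(3-methylbut-2-enyl)phenyl]-6-(5-methylhex-4-enoyl)-2,3-dihydro-4H-pyran-4-one | CC(C)=CCc1cc([C@@H]2CC(=O)C=C(C(=O)CCC=C(C)C)O2)cc(O[Si](C(C)C)(C(C)C)C(C)C)c1O[Si](C(C)C)(C(C)C)C(C)C | intermediate
13 | (2S)-2-[3,4-bis(triisopropylsilyloxy)-5-(3-methylbut-2-enyl)phenyl]-6-[5-methyl-2-(trifluoroacetyl)hex-4-enoyl]-2,3-dihydro-4H-pyran-4-one (diketone/enol, side-chain center unassigned) | CC(C)=CCc1cc([C@@H]2CC(=O)C=C(C(=O)C(CC=C(C)C)C(=O)C(F)(F)F)O2)cc(O[Si](C(C)C)(C(C)C)C(C)C)c1O[Si](C(C)C)(C(C)C)C(C)C | intermediate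
14 | (2S)-2-[3,4-bis(triisopropylsilyloxy)-5-(3-methylbut-2-enyl)phenyl]-6-(2-diazo-5-methylhex-4-enoyl)-2,3-dihydro-4H-pyran-4-one | CC(C)=CCc1cc([C@@H]2CC(=O)C=C(C(=O)C(=[N+]=[N-])CC=C(C)C)O2)cc(O[Si](C(C)C)(C(C)C)C(C)C)c1O[Si](C(C)C)(C(C)C)C(C)C | intermediate
15 | (triisopropylsilyloxy)acetylene | C#CO[Si](C(C)C)(C(C)C)C(C)C | starting material
16 | (2S)-2-[3,4-bis(triisopropylsilyloxy)-5-(3-methylbut-2-enyl)phenyl]-6-(5-methyl-1-oxohexa-1,4-dien-2-yl)-2,3-dihydro-4H-pyran-4-one (vinylketene) | CC(C)=CCc1cc([C@@H]2CC(=O)C=C(C(CC=C(C)C)=C=O)O2)cc(O[Si](C(C)C)(C(C)C)C(C)C)c1O[Si](C(C)C)(C(C)C)C(C)C | intermediate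
17 | (2S)-2-[3,4-bis(triisopropylsilyloxy)-5-(3-methylbut-2-enyl)phenyl]-6-[1-(3-methylbut-2-enyl)-4-oxo-2-(triisopropylsilyloxy)cyclobut-2-en-1-yl]-2,3-dihydro-4H-pyran-4-one (both epimers at the cyclobutene carbon) | CC(C)=CCc1cc([C@@H]2CC(=O)C=C(C3(CC=C(C)C)C(=O)C=C3O[Si](C(C)C)(C(C)C)C(C)C)O2)cc(O[Si](C(C)C)(C(C)C)C(C)C)c1O[Si](C(C)C)(C(C)C)C(C)C | intermediate
18 | (2S)-2-[3,4-bis(triisopropylsilyloxy)-5-(3-methylbut-2-enyl)phenyl]-6-[7-methyl-1-oxo-3-(triisopropylsilyloxy)octa-1,3,6-trien-4-yl]-2,3-dihydro-4H-pyran-4-one (dienylketene, alkene isomers interconvert by reversible ring opening) | CC(C)=CCc1cc([C@@H]2CC(=O)C=C(C(CC=C(C)C)=C(O[Si](C(C)C)(C(C)C)C(C)C)C=C=O)O2)cc(O[Si](C(C)C)(C(C)C)C(C)C)c1O[Si](C(C)C)(C(C)C)C(C)C | intermediate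
19 | (2S)-2-[3,4-bis(triisopropylsilyloxy)-5-(3-methylbut-2-enyl)phenyl]-8-(3-methylbut-2-enyl)-7-(triisopropylsilyloxy)-2,3-dihydro-4H-chromene-4,5(4aH)-dione (C4a unassigned) | CC(C)=CCc1cc([C@@H]2CC(=O)C3C(=O)C=C(O[Si](C(C)C)(C(C)C)C(C)C)C(CC=C(C)C)=C3O2)cc(O[Si](C(C)C)(C(C)C)C(C)C)c1O[Si](C(C)C)(C(C)C)C(C)C | intermediate
20 | (2S)-2-[3,4-bis(triisopropylsilyloxy)-5-(3-methylbut-2-enyl)phenyl]-5-hydroxy-8-(3-methylbut-2-enyl)-7-(triisopropylsilyloxy)-2,3-dihydro-4H-chromen-4-one | CC(C)=CCc1cc([C@@H]2CC(=O)c3c(O)cc(O[Si](C(C)C)(C(C)C)C(C)C)c(CC=C(C)C)c3O2)cc(O[Si](C(C)C)(C(C)C)C(C)C)c1O[Si](C(C)C)(C(C)C)C(C)C | intermediate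
21 | (2S)-2-[3,4-dihydroxy-5-(3-methylbut-2-enyl)phenyl]-5,7-dihydroxy-8-(3-methylbut-2-enyl)-2,3-dihydro-4H-chromen-4-one | CC(C)=CCc1cc([C@@H]2CC(=O)c3c(O)cc(O)c(CC=C(C)C)c3O2)cc(O)c1O | target

**Step count.** Total: 9 steps. Longest linear sequence: 8 steps (1 → 2 → 3 → 7 → 8 → 12 → 14 → 20 → 21, steps 1, 2, 4, 5, 6, 7, 8, 9); step 3 is a one-step branch.

**Steps most likely to fail**

Step 8. After loss of N2 the keto carbene may undergo 1,2-hydride shift from the allylic CH2 (to a dienone) faster than the alkenyl shift. The ketene may also be intercepted by the product phenol before the alkyne adds. The fallback installs the C8 prenyl group after ring A has been built. It sets out from acid 8. Acid chloride 10, made as in step 6, would be treated with trimethylsilyldiazomethane (MeCN/THF, 0 °C) to give (2S)-2-Ar-6-(2-diazoacetyl)-2,3-dihydro-4H-pyran-4-one F1, a diazo ketone whose diazo carbon bears only hydrogen, so that no hydride shift is possible. The same irradiation with 15 and warming should give (2S)-2-Ar-5-hydroxy-7-(triisopropylsilyloxy)-2,3-dihydro-4H-chromen-4-one F2. Mitsunobu etherification of its only free phenol with 3-methylbut-2-en-1-ol (PPh3, DIAD, THF) would give the 5-O-prenyl ether, (2S)-2-Ar-5-(3-methylbut-2-enyloxy)-7-(triisopropylsilyloxy)-2,3-dihydro-4H-chromen-4-one F3. A Claisen–Cope rearrangement catalysed by Eu(fod)3, tris(6,6,7,7,8,8,8-heptafluoro-2,2-dimethyloctane-3,5-dionato)europium, in CHCl3 at 60 °C should then move the prenyl group to C8 and rejoin the route at 20. The price is lower regiochemical certainty, since C6 isomers would have to be separated.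

Step 4. The ester-bearing diene is less nucleophilic than the usual dioxygenated dienes and the aldehyde is electron-rich. A slow catalysed addition would let a background, silyl-cation-mediated racemic pathway compete and erode facial selectivity. The fallback sets the stereocenter by allylation and builds ring C by Claisen condensation; it sets out from aldehyde 3. Keck allylation (allyltributylstannane, Ti(OiPr)4, (S)-BINOL, 4 Å MS, CH2Cl2, −20 °C) should give (1S)-1-Ar-but-3-en-1-ol F4. Tsuji–Wacker oxidation of the terminal alkene (PdCl2, CuCl, O2, DMF/H2O), which leaves the trisubstituted prenyl alkene alone, would give (4S)-4-Ar-4-hydroxybutan-2-one F5. Silylation (Et3SiCl, imidazole, CH2Cl2) would give (4S)-4-Ar-4-(triethylsilyloxy)butan-2-one F6. Kinetic enolisation at the methyl group (LiN(SiMe3)2, THF, −78 °C) and acylation with dimethyl oxalate would give methyl (6S)-6-Ar-2,4-dioxo-6-(triethylsilyloxy)hexanoate F7. TFA in CH2Cl2 at 0 °C would then remove the silyl group and cyclodehydrate F7, rejoining the route at 7.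

Step 7. Deprotonation may compete at C3 of ring C, and the resulting enolate would expel O1 (ring opening and loss of the C2 configuration). The side-chain enolate may also be acylated on oxygen. The fallback assembles the 1,3-dicarbonyl unit by acylation, so that no lithium amide meets ring C; it sets out from bromide 9 and acid 8. Bromide 9 would be converted (Mg, THF) to (4-methylpent-3-enyl)magnesium bromide F8 and added to ethyl trifluoroacetate at −78 °C (aq. HCl work-up) to give 1,1,1-trifluoro-6-methylhept-5-en-2-one F9. Soft enolisation of F9 (MgBr2·OEt2, iPr2NEt, CH2Cl2, 0 °C → rt) and C-acylation with acid chloride 10, made from 8 as in step 6, should give diketone 13 directly. The azide half of step 7 (MsN3, Et3N, H2O, MeCN) then gives 14; ketone 12 is bypassed.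

**Further compounds**

F1 | step 8 | (2S)-2-[3,4-bis(triisopropylsilyloxy)-5-(3-methylbut-2-enyl)phenyl]-6-(2-diazoacetyl)-2,3-dihydro-4H-pyran-4-one | CC(C)=CCc1cc([C@@H]2CC(=O)C=C(C(=O)C=[N+]=[N-])O2)cc(O[Si](C(C)C)(C(C)C)C(C)C)c1O[Si](C(C)C)(C(C)C)C(C)C
F2 | step 8 | (2S)-2-[3,4-bis(triisopropylsilyloxy)-5-(3-methylbut-2-enyl)phenyl]-5-hydroxy-7-(triisopropylsilyloxy)-2,3-dihydro-4H-chromen-4-one | CC(C)=CCc1cc([C@@H]2CC(=O)c3c(O)cc(O[Si](C(C)C)(C(C)C)C(C)C)cc3O2)cc(O[Si](C(C)C)(C(C)C)C(C)C)c1O[Si](C(C)C)(C(C)C)C(C)C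
F3 | step 8 | (2S)-2-[3,4-bis(triisopropylsilyloxy)-5-(3-methylbut-2-enyl)phenyl]-5-(3-methylbut-2-enyloxy)-7-(triisopropylsilyloxy)-2,3-dihydro-4H-chromen-4-one | CC(C)=CCc1cc([C@@H]2CC(=O)c3c(OCC=C(C)C)cc(O[Si](C(C)C)(C(C)C)C(C)C)cc3O2)cc(O[Si](C(C)C)(C(C)C)C(C)C)c1O[Si](C(C)C)(C(C)C)C(C)C
F4 | step 4 | (1S)-1-[3,4-bis(triisopropylsilyloxy)-5-(3-methylbut-2-enyl)phenyl]but-3-en-1-ol | C=CC[C@H](O)c1cc(CC=C(C)C)c(O[Si](C(C)C)(C(C)C)C(C)C)c(O[Si](C(C)C)(C(C)C)C(C)C)c1
F5 | step 4 | (4S)-4-[3,4-bis(triisopropylsilyloxy)-5-(3-methylbut-2-enyl)phenyl]-4-hydroxybutan-2-one | CC(=O)C[C@H](O)c1cc(CC=C(C)C)c(O[Si](C(C)C)(C(C)C)C(C)C)c(O[Si](C(C)C)(C(C)C)C(C)C)c1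
F6 | step 4 | (4S)-4-[3,4-bis(triisopropylsilyloxy)-5-(3-methylbut-2-enyl)phenyl]-4-(triethylsilyloxy)butan-2-one | CC(=O)C[C@H](O[Si](CC)(CC)CC)c1cc(CC=C(C)C)c(O[Si](C(C)C)(C(C)C)C(C)C)c(O[Si](C(C)C)(C(C)C)C(C)C)c1
F7 | step 4 | methyl (6S)-6-[3,4-bis(triisopropylsilyloxy)-5-(3-methylbut-2-enyl)phenyl]-2,4-dioxo-6-(triethylsilyloxy)hexanoate | COC(=O)C(=O)CC(=O)C[C@H](O[Si](CC)(CC)CC)c1cc(CC=C(C)C)c(O[Si](C(C)C)(C(C)C)C(C)C)c(O[Si](C(C)C)(C(C)C)C(C)C)c1
F8 | step 7 | (4-methylpent-3-en-1-yl)magnesium bromide | CC(C)=CCC[Mg]Br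
F9 | step 7 | 1,1,1-trifluoro-6-methylhept-5-en-2-one | CC(C)=CCCC(=O)C(F)(F)F
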